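The route rests on cutting the cinnamyl side chain between its allylic CH2 and the adjacent vinylic CH. That CH2 and the carbon bearing it (C2 of the 1‑aryl‑propane‑1,3‑diol unit) are traced back to the exocyclic C=CH2 of a Morita–Baylis–Hillman‑type 2‑methylene‑1,3‑diol monoester. In one operation, 9‑BBN adds to this 1,1‑disubstituted alkene under control of the neighbouring silyloxy‑bearing benzylic carbon (the carbinol on the 3,4‑dimethoxyphenyl ring), which sets the C2 stereocentre, and the primary alkylborane is cross‑coupled with (E)‑4‑methoxy‑β‑bromostyrene. The precursor already carries the (Z)‑2‑(silyloxymethyl)but‑2‑enoate ester, so only desilylation follows.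

Key step: step 11

Remark: the β‑keto ester, crotonaldehyde and (E)‑4‑methoxy‑β‑bromostyrene used as starting materials are taken as catalogue compounds.

Step 1
Reactants: 1 ethyl 3-(3,4-dimethoxyphenyl)-3-oxopropanoate
Product: 2 ethyl (3S)-3-(3,4-dimethoxyphenyl)-3-hydroxypropanoate
Conditions: RuCl[(S,S)-TsDPEN](p-cymene) (1 mol%), HCO2H/Et3N (5:2), DMF, 40 °C
Reagents that add atoms: none
Why: Noyori asymmetric transfer hydrogenation of an aryl ketone, in which the (S,S)-TsDPEN–Ru hydride should deliver hydrogen to the Re face through the CH/π-stabilised six-membered transition state and so set the (S)-carbinol centre that becomes the benzylic stereocentre of the target.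

Step 2
Reactants: 2 ethyl (3S)-3-(3,4-dimethoxyphenyl)-3-hydroxypropanoate
Product: 4 ethyl (2R,3S)-2-[(dimethylamino)methyl]-3-(3,4-dimethoxyphenyl)-3-hydroxypropanoate, via dilithium alkoxide-enolate 3 (not isolated)
Conditions: LDA (2.2 equiv), THF, −78 → −20 °C; CH2=NMe2+ I−, −78 °C → rt
Reagents that add atoms: N,N-dimethylmethyleneiminium iodide (Eschenmoser's salt), C=[N+](C)C.[I-]
Why: Fráter–Seebach-type Mannich alkylation of the chelated alkoxide-enolate at C2, which leaves the benzylic centre untouched and should give mainly the anti C2 epimer, a centre that is erased in step 3.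

Step 3
Reactants: 4 ethyl (2R,3S)-2-[(dimethylamino)methyl]-3-(3,4-dimethoxyphenyl)-3-hydroxypropanoate
Product: 6 ethyl 2-[(R)-(3,4-dimethoxyphenyl)(hydroxy)methyl]prop-2-enoate, via trimethylammonium iodide 5 (not isolated)
Conditions: MeI, MeOH, rt; then sat. aq. NaHCO3, CH2Cl2, rt
Reagents that add atoms: none
Why: N-methylation followed by base-induced E1cB (Hofmann-type) loss of trimethylamine is the standard α-methylenation of carbonyl compounds and should unveil the Morita–Baylis–Hillman-type acrylate without touching the carbinol centre (the descriptor becomes R only through a priority change).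

Step 4
Reactants: 6 ethyl 2-[(R)-(3,4-dimethoxyphenyl)(hydroxy)methyl]prop-2-enoate
Product: 7 ethyl 2-{(R)-[(tert-butyldimethylsilyl)oxy](3,4-dimethoxyphenyl)methyl}prop-2-enoate
Conditions: TBSCl, imidazole, DMF, rt
Reagents that add atoms: tert-butyldimethylsilyl chloride, CC(C)(C)[Si](C)(C)Cl
Why: Standard silylation of the secondary alcohol, which blocks the hydroxyl through reduction, esterification and hydroboration and supplies the bulky allylic OTBS group used for stereocontrol in step 11.

Step 5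
Reactants: 7 ethyl 2-{(R)-[(tert-butyldimethylsilyl)oxy](3,4-dimethoxyphenyl)methyl}prop-2-enoate
Product: 8 2-{(R)-[(tert-butyldimethylsilyl)oxy](3,4-dimethoxyphenyl)methyl}prop-2-en-1-ol
Conditions: DIBAL-H (2.5 equiv), CH2Cl2, −78 °C; Rochelle salt work-up
Reagents that add atoms: none
Why: DIBAL-H 1,2-reduction of the acrylate ester at low temperature should give the primary allylic alcohol and leave the silyl ether and the stereocentre untouched.

Step 6
Reactants: 9 (E)-but-2-enal
Product: 10 (Z)-2-iodobut-2-enal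
Conditions: I2, K2CO3, DMAP (20 mol%), THF/H2O (1:1), rt
Reagents that add atoms: iodine, II
Why: Amine-catalysed α-iodination of an enal (Baylis–Hillman-type addition of DMAP, iodination of the enolate, elimination of DMAP) should give the thermodynamically preferred (Z)-α-iodoenal with methyl cis to iodine.

Step 7
Reactants: 10 (Z)-2-iodobut-2-enal
Product: 11 (Z)-2-iodobut-2-en-1-ol
Conditions: NaBH4, THF/H2O (9:1), 0 °C
Reagents that add atoms: none
Why: Chemoselective borohydride 1,2-reduction of the aldehyde, with retention of the alkene geometry and of the C–I bond.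

Step 8
Reactants: 11 (Z)-2-iodobut-2-en-1-ol
Product: 12 tert-butyl{[(2Z)-2-iodobut-2-en-1-yl]oxy}dimethylsilane
Conditions: TBSCl, imidazole, CH2Cl2, rt
Reagents that add atoms: tert-butyldimethylsilyl chloride, CC(C)(C)[Si](C)(C)Cl
Why: Standard silylation of the primary alcohol so that the hydroxyl interferes neither with the organolithium nor with the Mitsunobu reaction.

Step 9
Reactants: 12 tert-butyl{[(2Z)-2-iodobut-2-en-1-yl]oxy}dimethylsilane
Product: 14 (2Z)-2-({[tert-butyl(dimethyl)silyl]oxy}methyl)but-2-enoic acid, via vinyllithium 13 (not isolated)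
Conditions: t-BuLi (2.1 equiv), Et2O, −78 °C; CO2 (g), −78 → 0 °C; cold 0.5 M HCl to pH 3
Reagents that add atoms: carbon dioxide, O=C=O
Why: Iodine–lithium exchange and carboxylation of the configurationally stable vinyllithium both proceed with retention (the classical route to angelic acid from a 2-halobut-2-ene), so methyl should end up cis to the carboxyl group.

Step 10
Reactants: 8 2-{(R)-[(tert-butyldimethylsilyl)oxy](3,4-dimethoxyphenyl)methyl}prop-2-en-1-ol; 14 (2Z)-2-({[tert-butyl(dimethyl)silyl]oxy}methyl)but-2-enoic acid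
Product: 15 2-{(R)-[(tert-butyldimethylsilyl)oxy](3,4-dimethoxyphenyl)methyl}prop-2-en-1-yl (2Z)-2-({[tert-butyl(dimethyl)silyl]oxy}methyl)but-2-enoate
Conditions: PPh3, DIAD, THF, 0 °C → rt
Reagents that add atoms: none
Why: Mitsunobu esterification activates the primary allylic alcohol and not the acid, so the isomerisation-prone (Z)-enoate never becomes an acylating species, and SN2 and SN2′ attack on the 2-substituted allyl unit give the same product.

Step 11
Reactants: 15 2-{(R)-[(tert-butyldimethylsilyl)oxy](3,4-dimethoxyphenyl)methyl}prop-2-en-1-yl (2Z)-2-({[tert-butyl(dimethyl)silyl]oxy}methyl)but-2-enoate; 16 (E)-1-(2-bromoethenyl)-4-methoxybenzene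
Product: 18 (2R,3S)-3-{[tert-butyl(dimethyl)silyl]oxy}-3-(3,4-dimethoxyphenyl)-2-[(2E)-3-(4-methoxyphenyl)prop-2-en-1-yl]propyl (2Z)-2-({[tert-butyl(dimethyl)silyl]oxy}methyl)but-2-enoate, via B-alkyl-9-BBN 17 (not isolated)
Conditions: 9-BBN (1.5 equiv), THF, 0 °C → rt; then H2O, Cs2CO3, 16, Pd(dppf)Cl2·CH2Cl2 (5 mol%), AsPh3 (10 mol%), DMF, rt
Reagents that add atoms: none
Why: 9-BBN adds across the terminal C=CH2 of 15 through a four-centre transition state (boron to CH2, hydride to C2), and the B-alkyl-9-BBN 17 is taken directly into a Suzuki–Miyaura coupling (oxidative addition of Pd(0) into the C–Br bond of 16, base-assisted transmetalation of the primary alkyl group, reductive elimination) that forms the allylic CH2–vinylic CH bond with retention of the E geometry. The closest known reaction type is the Still–Barrish anti-selective hydroboration of 1,1-disubstituted allylic alcohol derivatives combined with B-alkyl Suzuki–Miyaura coupling. No ring is closed. The new stereocentre C2 is controlled by the adjacent silyloxy-bearing benzylic centre: in the favoured staggered transition state the aryl group lies anti to the incoming borane, the allylic C–H points inside toward the bulky reagent and the OTBS group outside, so hydride should reach the face that places CH2O-acyl and OTBS anti along the B–CH2–C2–C3–aryl chain, i.e. (2R,3S). The step needs this facial selectivity (secured by the bulk of 9-BBN and the aryl/OTBS pair), terminal regioselectivity (secured by the 1,1-disubstitution) and chemoselectivity over the trisubstituted, electron-poor enoate alkene, which reacts far more slowly with 9-BBN.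

Step 12
Reactants: 18 (2R,3S)-3-{[tert-butyl(dimethyl)silyl]oxy}-3-(3,4-dimethoxyphenyl)-2-[(2E)-3-(4-methoxyphenyl)prop-2-en-1-yl]propyl (2Z)-2-({[tert-butyl(dimethyl)silyl]oxy}methyl)but-2-enoate
Product: 19 (2R,3S)-3-(3,4-dimethoxyphenyl)-3-hydroxy-2-[(2E)-3-(4-methoxyphenyl)prop-2-en-1-yl]propyl (2Z)-2-(hydroxymethyl)but-2-enoate
Conditions: HF·pyridine, pyridine, THF, 0 °C → rt
Reagents that add atoms: none
Why: Fluoride-mediated cleavage of both silyl ethers under buffered, weakly acidic conditions should avoid acyl migration to the liberated benzylic hydroxyl and leave the ester, both alkenes and both stereocentres untouched.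

Compound list
1 | ethyl 3-(3,4-dimethoxyphenyl)-3-oxopropanoate | CCOC(=O)CC(=O)c1ccc(OC)c(OC)c1 | starting material
2 | ethyl (3S)-3-(3,4-dimethoxyphenyl)-3-hydroxypropanoate | CCOC(=O)C[C@H](O)c1ccc(OC)c(OC)c1 | intermediate
3 | dilithium alkoxide-enolate of 2 | CCO/C([O-])=C/[C@H]([O-])c1ccc(OC)c(OC)c1.[Li+].[Li+] | intermediate
4 | ethyl (2R,3S)-2-[(dimethylamino)methyl]-3-(3,4-dimethoxyphenyl)-3-hydroxypropanoate | CCOC(=O)[C@H](CN(C)C)[C@H](O)c1ccc(OC)c(OC)c1 | intermediate
5 | [(2R,3S)-2-(ethoxycarbonyl)-3-(3,4-dimethoxyphenyl)-3-hydroxypropyl]trimethylammonium iodide | CCOC(=O)[C@H](C[N+](C)(C)C)[C@H](O)c1ccc(OC)c(OC)c1.[I-] | intermediate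
6 | ethyl 2-[(R)-(3,4-dimethoxyphenyl)(hydroxy)methyl]prop-2-enoate | C=C(C(=O)OCC)[C@H](O)c1ccc(OC)c(OC)c1 | intermediate
7 | ethyl 2-{(R)-[(tert-butyldimethylsilyl)oxy](3,4-dimethoxyphenyl)methyl}prop-2-enoate | C=C(C(=O)OCC)[C@H](O[Si](C)(C)C(C)(C)C)c1ccc(OC)c(OC)c1 | intermediate
8 | 2-{(R)-[(tert-butyldimethylsilyl)oxy](3,4-dimethoxyphenyl)methyl}prop-2-en-1-ol | C=C(CO)[C@H](O[Si](C)(C)C(C)(C)C)c1ccc(OC)c(OC)c1 | intermediate
9 | (E)-but-2-enal (crotonaldehyde) | C/C=C/C=O | starting material
10 | (Z)-2-iodobut-2-enal | C/C=C(\I)C=O | intermediate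
11 | (Z)-2-iodobut-2-en-1-ol | C/C=C(\I)CO | intermediate
12 | tert-butyl{[(2Z)-2-iodobut-2-en-1-yl]oxy}dimethylsilane | C/C=C(\I)CO[Si](C)(C)C(C)(C)C | intermediate
13 | [(2E)-1-{[tert-butyl(dimethyl)silyl]oxy}but-2-en-2-yl]lithium | C/C=C(\[Li])CO[Si](C)(C)C(C)(C)C | intermediate
14 | (2Z)-2-({[tert-butyl(dimethyl)silyl]oxy}methyl)but-2-enoic acid | C/C=C(/CO[Si](C)(C)C(C)(C)C)C(=O)O | intermediate
15 | 2-{(R)-[(tert-butyldimethylsilyl)oxy](3,4-dimethoxyphenyl)methyl}prop-2-en-1-yl (2Z)-2-({[tert-butyl(dimethyl)silyl]oxy}methyl)but-2-enoate | C/C=C(/CO[Si](C)(C)C(C)(C)C)C(=O)OCC(=C)[C@H](O[Si](C)(C)C(C)(C)C)c1ccc(OC)c(OC)c1 | intermediate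
16 | (E)-1-(2-bromoethenyl)-4-methoxybenzene | Br/C=C/c1ccc(OC)cc1 | starting material
17 | (2R,3S)-2-[(9-borabicyclo[3.3.1]nonan-9-yl)methyl]-3-{[tert-butyl(dimethyl)silyl]oxy}-3-(3,4-dimethoxyphenyl)propyl (2Z)-2-({[tert-butyl(dimethyl)silyl]oxy}methyl)but-2-enoate | C/C=C(/CO[Si](C)(C)C(C)(C)C)C(=O)OC[C@@H](CB1C2CCCC1CCC2)[C@H](O[Si](C)(C)C(C)(C)C)c1ccc(OC)c(OC)c1 | intermediate
18 | (2R,3S)-3-{[tert-butyl(dimethyl)silyl]oxy}-3-(3,4-dimethoxyphenyl)-2-[(2E)-3-(4-methoxyphenyl)prop-2-en-1-yl]propyl (2Z)-2-({[tert-butyl(dimethyl)silyl]oxy}methyl)but-2-enoate | C/C=C(/CO[Si](C)(C)C(C)(C)C)C(=O)OC[C@@H](C/C=C/c1ccc(OC)cc1)[C@H](O[Si](C)(C)C(C)(C)C)c1ccc(OC)c(OC)c1 | intermediate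
19 | (2R,3S)-3-(3,4-dimethoxyphenyl)-3-hydroxy-2-[(2E)-3-(4-methoxyphenyl)prop-2-en-1-yl]propyl (2Z)-2-(hydroxymethyl)but-2-enoate | C/C=C(/CO)C(=O)OC[C@@H](C/C=C/c1ccc(OC)cc1)[C@H](O)c1ccc(OC)c(OC)c1 | target

Total step count: 12. Longest linear sequence: 8 steps (steps 1–5, 10, 11, 12).

Steps most likely to fail

Step 11. The hydride may be delivered to both faces of the 1,1-disubstituted alkene with too little discrimination, because the aryl and silyloxy groups compete for the anti position, so the C2 epimer would be carried into the coupling; slow reduction of the enoate by 9-BBN is a second risk. The fallback sets both stereocentres by an auxiliary-controlled syn-aldol reaction and makes the CH2–CH= bond earlier by Negishi coupling. It sets out from 16: coupling with (3-ethoxy-3-oxopropyl)zinc bromide (Pd(PPh3)4, THF) should give ethyl (4E)-5-(4-methoxyphenyl)pent-4-enoate F1, and saponification (LiOH, THF/H2O) the acid (4E)-5-(4-methoxyphenyl)pent-4-enoic acid F2. Activation with pivaloyl chloride/Et3N and reaction with lithiated (S)-4-benzyloxazolidin-2-one should give (4S)-4-benzyl-3-[(4E)-5-(4-methoxyphenyl)pent-4-enoyl]-1,3-oxazolidin-2-one F3. Its Z-boron enolate (Bu2BOTf, iPr2NEt, CH2Cl2, −78 °C) should add to 3,4-dimethoxybenzaldehyde to give the Evans syn-aldol adduct (4S)-4-benzyl-3-{(2S,4E)-2-[(S)-(3,4-dimethoxyphenyl)(hydroxy)methyl]-5-(4-methoxyphenyl)pent-4-enoyl}-1,3-oxazolidin-2-one F4. Silylation (TBSOTf, 2,6-lutidine) gives the silyl ether of the aldol adduct F5, and LiBH4 (THF/MeOH) removes the auxiliary to give (2R,3S)-3-{[tert-butyl(dimethyl)silyl]oxy}-3-(3,4-dimethoxyphenyl)-2-[(2E)-3-(4-methoxyphenyl)prop-2-en-1-yl]propan-1-ol F6. Mitsunobu esterification of this alcohol with 14 (PPh3, DIAD) comes back to the route at 18.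

Step 9. The 2-lithioallyl silyl ether may fragment by β-elimination of silanolate or undergo O→C silyl migration before it is carboxylated, and the silyl ether may be lost on acidification. The fallback replaces the organolithium by palladium catalysis. It sets out from 12: methoxycarbonylation (Pd(OAc)2, PPh3, CO 1 atm, MeOH, Et3N, DMF, 60 °C), which proceeds with retention at the vinyl carbon, should give methyl (2Z)-2-({[tert-butyl(dimethyl)silyl]oxy}methyl)but-2-enoate F7. Neutral ester cleavage with Me3SnOH (1,2-dichloroethane, 80 °C) comes back to the route at 14.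

Step 2. Carbon–carbon bond formation with the sparingly soluble iminium salt may be slow and heterogeneous, so that the dianion is consumed by proton transfer or retro-aldol cleavage on warming. The fallback uses hydroxymethylation and dehydration in place of the Mannich–Hofmann sequence. It sets out from 2: the dianion (LDA, THF, −78 °C) is trapped with gaseous formaldehyde to give ethyl (2R,3S)-3-(3,4-dimethoxyphenyl)-3-hydroxy-2-(hydroxymethyl)propanoate F8. Selective sulfonylation of the primary hydroxyl (MsCl, Et3N, CH2Cl2, −20 °C) should give ethyl (2R,3S)-3-(3,4-dimethoxyphenyl)-3-hydroxy-2-{[(methylsulfonyl)oxy]methyl}propanoate F9, and DBU-induced E1cB elimination comes back to the route at 6.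

Further compounds
F1 | step 11 | ethyl (4E)-5-(4-methoxyphenyl)pent-4-enoate | CCOC(=O)CC/C=C/c1ccc(OC)cc1
F2 | step 11 | (4E)-5-(4-methoxyphenyl)pent-4-enoic acid | OC(=O)CC/C=C/c1ccc(OC)cc1
F3 | step 11 | (4S)-4-benzyl-3-[(4E)-5-(4-methoxyphenyl)pent-4-enoyl]-1,3-oxazolidin-2-one | O=C1OC[C@H](Cc2ccccc2)N1C(=O)CC/C=C/c1ccc(OC)cc1
F4 | step 11 | (4S)-4-benzyl-3-{(2S,4E)-2-[(S)-(3,4-dimethoxyphenyl)(hydroxy)methyl]-5-(4-methoxyphenyl)pent-4-enoyl}-1,3-oxazolidin-2-one | O=C1OC[C@H](Cc2ccccc2)N1C(=O)[C@@H](C/C=C/c1ccc(OC)cc1)[C@H](O)c1ccc(OC)c(OC)c1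
F5 | step 11 | (4S)-4-benzyl-3-{(2S,4E)-2-[(S)-{[tert-butyl(dimethyl)silyl]oxy}(3,4-dimethoxyphenyl)methyl]-5-(4-methoxyphenyl)pent-4-enoyl}-1,3-oxazolidin-2-one | O=C1OC[C@H](Cc2ccccc2)N1C(=O)[C@@H](C/C=C/c1ccc(OC)cc1)[C@H](O[Si](C)(C)C(C)(C)C)c1ccc(OC)c(OC)c1
F6 | step 11 | (2R,3S)-3-{[tert-butyl(dimethyl)silyl]oxy}-3-(3,4-dimethoxyphenyl)-2-[(2E)-3-(4-methoxyphenyl)prop-2-en-1-yl]propan-1-ol | OC[C@@H](C/C=C/c1ccc(OC)cc1)[C@H](O[Si](C)(C)C(C)(C)C)c1ccc(OC)c(OC)c1
F7 | step 9 | methyl (2Z)-2-({[tert-butyl(dimethyl)silyl]oxy}methyl)but-2-enoate | C/C=C(/CO[Si](C)(C)C(C)(C)C)C(=O)OC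
F8 | step 2 | ethyl (2R,3S)-3-(3,4-dimethoxyphenyl)-3-hydroxy-2-(hydroxymethyl)propanoate | CCOC(=O)[C@H](CO)[C@H](O)c1ccc(OC)c(OC)c1
F9 | step 2 | ethyl (2R,3S)-3-(3,4-dimethoxyphenyl)-3-hydroxy-2-{[(methylsulfonyl)oxy]methyl}propanoate | CCOC(=O)[C@H](COS(C)(=O)=O)[C@H](O)c1ccc(OC)c(OC)c1
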